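**Strategy.** The route rests on cutting the bond between C8 of ring A (the benzenoid ring) of the carbinol-bound coumarin and the carbinol carbon, taken one oxidation level higher as an aryl ketone. The key step exploits two features: both aryl groups are the same 5,7-dimethoxycoumarin-8-yl unit, so one iodide, 8-iodolimettin, feeds both halves, and the carbinol carbon is the only oxidised carbon of the C10 core, lying between C8 and ring carbon C1. The arylzinc of the iodide is joined under palladium catalysis to the S-ethyl thioester of the fully elaborated (1S,2R)-cyclohexenecarboxylic acid, made by an auxiliary-controlled Diels–Alder reaction. A reagent-controlled ketone reduction then sets the carbinol centre.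

Key step: step 7

Remark on the chemistry: electrophilic iodination of limettin is taken to occur at C8, the ring A position between O1 and the 7-methoxy group, as is usual for 5,7-dimethoxycoumarins; the cyclohexene is numbered with C1 bearing the carbonyl or carbinol carbon, C2 the aryl group, C3=C4 the double bond and C6 the gem-dimethyl carbon.

Step 1
Reactants: 1 5,7-dimethoxy-2H-chromen-2-one (limettin)
Product: 2 8-iodo-5,7-dimethoxy-2H-chromen-2-one
Conditions: NIS (1.05 equiv), TFA (cat.), MeCN, 0 °C → rt
Reagents that add atoms: N-iodosuccinimide, O=C1CCC(=O)N1I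
Why: Electrophilic aromatic iodination with acid-activated NIS should take place at C8 of ring A, which is ortho to O1 and to the 7-methoxy group and para to the 5-methoxy group, the pyranone double bond being much less nucleophilic.

Step 2
Reactants: 3 2-methylbut-1-en-3-yne; 4 pinacolborane
Product: 5 (E)-4,4,5,5-tetramethyl-2-(3-methylbuta-1,3-dien-1-yl)-1,3,2-dioxaborolane
Conditions: Cp2Zr(H)Cl (5 mol%), Et3N (10 mol%), neat, 60 °C
Reagents that add atoms: none
Why: Zirconium-catalysed syn hydroboration of the terminal alkyne places boron on the terminal carbon and should give the E alkenylboronate, the 1,1-disubstituted alkene being inert to pinacolborane under these conditions.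

Step 3
Reactants: 2 8-iodo-5,7-dimethoxy-2H-chromen-2-one; 5 (E)-4,4,5,5-tetramethyl-2-(3-methylbuta-1,3-dien-1-yl)-1,3,2-dioxaborolane
Product: 6 5,7-dimethoxy-8-[(1E)-3-methylbuta-1,3-dien-1-yl]-2H-chromen-2-one
Conditions: Pd(dppf)Cl2 (5 mol%), K3PO4, THF/H2O, 60 °C
Reagents that add atoms: none
Why: Suzuki–Miyaura coupling of the aryl iodide with the alkenylboronate proceeds with retention of the E geometry, and the mild phosphate base should spare the lactone.

Step 4
Reactants: 7 (R)-4-benzyloxazolidin-2-one; 8 3-methylbut-2-enoyl chloride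
Product: 10 (R)-4-benzyl-3-(3-methylbut-2-enoyl)oxazolidin-2-one, via N-lithio-oxazolidinone 9 (not isolated)
Conditions: n-BuLi, THF, −78 °C; then 8, −78 → 0 °C
Reagents that add atoms: none
Why: N-acylation of the lithiated Evans oxazolidinone with the acid chloride at low temperature is standard, avoids deconjugation of the enoyl group and leaves the auxiliary stereocenter untouched.

Step 5
Reactants: 6 5,7-dimethoxy-8-[(1E)-3-methylbuta-1,3-dien-1-yl]-2H-chromen-2-one; 10 (R)-4-benzyl-3-(3-methylbut-2-enoyl)oxazolidin-2-one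
Product: 11 (4R)-4-benzyl-3-{[(1R,2R)-2-(5,7-dimethoxy-2-oxo-2H-chromen-8-yl)-4,6,6-trimethylcyclohex-3-en-1-yl]carbonyl}-1,3-oxazolidin-2-one
Conditions: 10 (1.5 equiv), Me2AlCl (3 equiv), CH2Cl2, −78 → −20 °C; then 1 M HCl
Reagents that add atoms: none
Why: In this Evans auxiliary-controlled Diels–Alder reaction Me2AlCl chelates both imide carbonyls to give a cationic s-cis dienophile reactive enough for a β,β-disubstituted enoyl group, the doubly donor-substituted diene bonds through its CH2 terminus to the CMe2 carbon (ortho/para rule), and endo approach to the Cα Re face anti to the benzyl group should set C2 as R and C1 as R (cis).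

Step 6
Reactants: 11 (4R)-4-benzyl-3-{[(1R,2R)-2-(5,7-dimethoxy-2-oxo-2H-chromen-8-yl)-4,6,6-trimethylcyclohex-3-en-1-yl]carbonyl}-1,3-oxazolidin-2-one
Product: 13 S-ethyl (1S,2R)-2-(5,7-dimethoxy-2-oxo-2H-chromen-8-yl)-4,6,6-trimethylcyclohex-3-ene-1-carbothioate, via cis-thioester 12 (not isolated)
Conditions: EtSH, n-BuLi, THF, 0 °C; then DBU (0.2 equiv), rt
Reagents that add atoms: ethanethiol, CCS
Why: Thiolysis of the Evans imide at the exocyclic carbonyl by lithium ethanethiolate releases the auxiliary to give cis-thioester 12, whose acidic α-hydrogen is then exchanged by DBU so that C1 equilibrates to the diequatorial trans arrangement (1S) under thermodynamic control while the non-enolisable C2 stays R.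

Step 7
Reactants: 2 8-iodo-5,7-dimethoxy-2H-chromen-2-one; 13 S-ethyl (1S,2R)-2-(5,7-dimethoxy-2-oxo-2H-chromen-8-yl)-4,6,6-trimethylcyclohex-3-ene-1-carbothioate
Product: 15 8-{[(1S,2R)-2-(5,7-dimethoxy-2-oxo-2H-chromen-8-yl)-4,6,6-trimethylcyclohex-3-en-1-yl]carbonyl}-5,7-dimethoxy-2H-chromen-2-one, via arylzinc iodide 14 (not isolated)
Conditions: 2, Zn dust, LiCl, THF, 40 °C; then 13, Pd2(dba)3 (2.5 mol%), SPhos (10 mol%), THF/NMP, 40 °C
Reagents that add atoms: none
Why: Zerovalent palladium inserts into the C(acyl)–S bond of thioester 13, the thiophilic zinc of 14 takes the thiolate in the transmetalation, and reductive elimination forges the bond between C8 of ring A and the carbonyl carbon. The closest known reaction type is the Fukuyama thioester–organozinc ketone synthesis, an acyl Negishi coupling. No ring is closed and no stereocenter is created: C2 is untouched, and C1, now alpha to the ketone, keeps its trans configuration because the medium is neutral and that configuration is also the thermodynamic one. The step needs chemoselectivity for the thioester over two coumarin lactones and their enoate double bonds, which the low nucleophilicity of the arylzinc and the much readier oxidative addition of the C–S bond should secure. It also needs two hindered partners to meet, for which the bulky electron-rich ligand SPhos is chosen, and the position of arylation is fixed by the iodine placed at C8 in step 1.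

Step 8
Reactants: 15 8-{[(1S,2R)-2-(5,7-dimethoxy-2-oxo-2H-chromen-8-yl)-4,6,6-trimethylcyclohex-3-en-1-yl]carbonyl}-5,7-dimethoxy-2H-chromen-2-one
Product: 16 8-{(S)-hydroxy[(1S,2R)-2-(5,7-dimethoxy-2-oxo-2H-chromen-8-yl)-4,6,6-trimethylcyclohex-3-en-1-yl]methyl}-5,7-dimethoxy-2H-chromen-2-one
Conditions: 2-methyl-CBS-oxazaborolidine (0.5 equiv, enantiomer chosen for the carbinol configuration of 16), catecholborane (2 equiv), toluene, −40 → 0 °C
Reagents that add atoms: none
Why: In this Corey–Bakshi–Shibata reduction the selected enantiomer of the oxazaborolidine should bind the ketone anti to the aryl group (the large substituent) and deliver hydride to the face that gives the (S)-carbinol, which is also the Felkin–Anh face (attack anti to the C1–C6 bond to the quaternary carbon), while catecholborane at low temperature leaves the trisubstituted alkene and both lactones untouched.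

**Compound list**

1 | 5,7-dimethoxy-2H-chromen-2-one (limettin) | COc1cc(OC)c2ccc(=O)oc2c1 | starting material
2 | 8-iodo-5,7-dimethoxy-2H-chromen-2-one | COc1cc(OC)c2ccc(=O)oc2c1I | intermediate
3 | 2-methylbut-1-en-3-yne | C=C(C)C#C | starting material
4 | pinacolborane (4,4,5,5-tetramethyl-1,3,2-dioxaborolane) | CC1(C)OBOC1(C)C | starting material
5 | (E)-4,4,5,5-tetramethyl-2-(3-methylbuta-1,3-dien-1-yl)-1,3,2-dioxaborolane | C=C(C)/C=C/B1OC(C)(C)C(C)(C)O1 | intermediate
6 | 5,7-dimethoxy-8-[(1E)-3-methylbuta-1,3-dien-1-yl]-2H-chromen-2-one | COc1cc(OC)c2ccc(=O)oc2c1/C=C/C(C)=C | intermediate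
7 | (R)-4-benzyloxazolidin-2-one | O=C1N[C@H](Cc2ccccc2)CO1 | starting material
8 | 3-methylbut-2-enoyl chloride | CC(C)=CC(=O)Cl | starting material
9 | N-lithio-oxazolidinone (lithium salt of 7) | [Li]N1[C@H](Cc2ccccc2)COC1=O | intermediate (not isolated)
10 | (R)-4-benzyl-3-(3-methylbut-2-enoyl)oxazolidin-2-one | CC(C)=CC(=O)N1[C@H](Cc2ccccc2)COC1=O | intermediate
11 | (4R)-4-benzyl-3-{[(1R,2R)-2-(5,7-dimethoxy-2-oxo-2H-chromen-8-yl)-4,6,6-trimethylcyclohex-3-en-1-yl]carbonyl}-1,3-oxazolidin-2-one | O=C([C@@H]1[C@H](c2c(OC)cc(OC)c3ccc(=O)oc23)C=C(C)CC1(C)C)N1[C@H](Cc2ccccc2)COC1=O | intermediate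
12 | cis-thioester, S-ethyl (1R,2R)-2-(5,7-dimethoxy-2-oxo-2H-chromen-8-yl)-4,6,6-trimethylcyclohex-3-ene-1-carbothioate | CCSC(=O)[C@@H]1[C@H](c2c(OC)cc(OC)c3ccc(=O)oc23)C=C(C)CC1(C)C | intermediate (not isolated)
13 | S-ethyl (1S,2R)-2-(5,7-dimethoxy-2-oxo-2H-chromen-8-yl)-4,6,6-trimethylcyclohex-3-ene-1-carbothioate | CCSC(=O)[C@H]1[C@H](c2c(OC)cc(OC)c3ccc(=O)oc23)C=C(C)CC1(C)C | intermediate
14 | arylzinc iodide, (5,7-dimethoxy-2-oxo-2H-chromen-8-yl)zinc iodide | COc1cc(OC)c2ccc(=O)oc2c1[Zn]I | intermediate (not isolated)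
15 | 8-{[(1S,2R)-2-(5,7-dimethoxy-2-oxo-2H-chromen-8-yl)-4,6,6-trimethylcyclohex-3-en-1-yl]carbonyl}-5,7-dimethoxy-2H-chromen-2-one | COc1cc(OC)c2ccc(=O)oc2c1C(=O)[C@H]1[C@H](c2c(OC)cc(OC)c3ccc(=O)oc23)C=C(C)CC1(C)C | intermediate
16 | 8-{(S)-hydroxy[(1S,2R)-2-(5,7-dimethoxy-2-oxo-2H-chromen-8-yl)-4,6,6-trimethylcyclohex-3-en-1-yl]methyl}-5,7-dimethoxy-2H-chromen-2-one | COc1cc(OC)c2ccc(=O)oc2c1[C@@H](O)[C@H]1[C@H](c2c(OC)cc(OC)c3ccc(=O)oc23)C=C(C)CC1(C)C | target

**Step count.** Total: 8 steps. Longest linear sequence: 6 steps (1 → 2 → 6 → 11 → 13 → 15 → 16, steps 1, 3, 5, 6, 7 and 8).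

**Steps most likely to fail**

Step 5. The β,β-dimethyl enoyl imide may react too slowly, so that Lewis acid-induced oligomerisation of diene 6 competes, and leakage into the exo manifold would erode the enantiomeric purity once C1 is equilibrated in step 6. The fallback sets the two ring stereocenters by an Ireland–Claisen rearrangement and closes the ring by metathesis; it sets out from 2 and returns to the route at 13. Heck reaction of 2 with methyl vinyl ketone (Pd(OAc)2, Et3N, DMF, 80 °C) should give enone F1. Reduction with (R)-2-methyl-CBS-oxazaborolidine and catecholborane should give (S,E)-allylic alcohol F2. Esterification (DCC, DMAP) with 3,3,5-trimethylhex-5-enoic acid F3, itself made from commercial 3,3-dimethyl-5-oxohexanoic acid by Wittig methylenation with Ph3P=CH2, should give ester F4. LDA and TMSCl in THF at −78 °C should give the (E)-silyl ketene acetal F5, which on warming rearranges through a chair transition state to silyl ester F6; this is hydrolysed on work-up to acid F7, with C2 as R and C1 as S by chirality transfer from the carbinol centre. EtSH, DCC and DMAP should give acyclic thioester F8, and ring-closing metathesis (second-generation Hoveyda–Grubbs catalyst, toluene, 80 °C) closes the C3=C4 bond with loss of propene to give 13.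

Step 7. Oxidative addition into the hindered thioester and transmetalation of the di-ortho-substituted arylzinc may both be slow, so that protodezincation and homocoupling of 14 take over. The fallback is an electrophilic acylation that needs no organometallic; it sets out from 13 and returns to the route at 15. Silver-assisted hydrolysis (AgOTf, THF/H2O) should give carboxylic acid F9, and 1-chloro-N,N,2-trimethylprop-1-en-1-amine in CH2Cl2 should convert it under neutral conditions into acid chloride F10. Friedel–Crafts acylation of limettin 1 (excess) with F10 and SnCl4 in CH2Cl2 at −40 °C, in which the small acylium ion attacks the nucleophilic C8 of ring A, should give 15.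

Step 8. Hydride delivery to a ketone flanked by a di-ortho-substituted aryl group and an α-branched ring carbon may be slow and may show poor facial selectivity. The fallback forms the carbinol centre in the carbon–carbon bond-forming event instead, which exchanges the roles of aryl and hydrogen and therefore inverts the sense of induction; it sets out from 13 and returns to the route at 16. Fukuyama reduction of 13 (Et3SiH, Pd/C, acetone) should give aldehyde F11. Nozaki–Hiyama–Kishi coupling with iodide 2 (CrCl2, NiCl2 (cat.), DMF) should generate arylchromium dichloride F12, which adds to the aldehyde to give 16 after separation from its carbinol epimer.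

**Further compounds**

F1 | step 5 | 5,7-dimethoxy-8-[(1E)-3-oxobut-1-en-1-yl]-2H-chromen-2-one | COc1cc(OC)c2ccc(=O)oc2c1/C=C/C(C)=O
F2 | step 5 | 8-[(1E,3S)-3-hydroxybut-1-en-1-yl]-5,7-dimethoxy-2H-chromen-2-one | C[C@H](O)/C=C/c1c(OC)cc(OC)c2ccc(=O)oc12
F3 | step 5 | 3,3,5-trimethylhex-5-enoic acid | OC(=O)CC(C)(C)CC(C)=C
F4 | step 5 | (2S,3E)-4-(5,7-dimethoxy-2-oxo-2H-chromen-8-yl)but-3-en-2-yl 3,3,5-trimethylhex-5-enoate | C[C@H](OC(=O)CC(C)(C)CC(C)=C)/C=C/c1c(OC)cc(OC)c2ccc(=O)oc12
F5 | step 5 | (E)-trimethylsilyl ketene acetal of F4 | C[C@H](O/C(O[Si](C)(C)C)=C\C(C)(C)CC(C)=C)/C=C/c1c(OC)cc(OC)c2ccc(=O)oc12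
F6 | step 5 | trimethylsilyl (2S,3R,4E)-3-(5,7-dimethoxy-2-oxo-2H-chromen-8-yl)-2-(2,4-dimethylpent-4-en-2-yl)hex-4-enoate | C[Si](C)(C)OC(=O)[C@H](C(C)(C)CC(C)=C)[C@H](c1c(OC)cc(OC)c2ccc(=O)oc12)/C=C/C
F7 | step 5 | (2S,3R,4E)-3-(5,7-dimethoxy-2-oxo-2H-chromen-8-yl)-2-(2,4-dimethylpent-4-en-2-yl)hex-4-enoic acid | OC(=O)[C@H](C(C)(C)CC(C)=C)[C@H](c1c(OC)cc(OC)c2ccc(=O)oc12)/C=C/C
F8 | step 5 | S-ethyl (2S,3R,4E)-3-(5,7-dimethoxy-2-oxo-2H-chromen-8-yl)-2-(2,4-dimethylpent-4-en-2-yl)hex-4-enethioate | CCSC(=O)[C@H](C(C)(C)CC(C)=C)[C@H](c1c(OC)cc(OC)c2ccc(=O)oc12)/C=C/C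
F9 | step 7 | (1S,2R)-2-(5,7-dimethoxy-2-oxo-2H-chromen-8-yl)-4,6,6-trimethylcyclohex-3-ene-1-carboxylic acid | OC(=O)[C@H]1[C@H](c2c(OC)cc(OC)c3ccc(=O)oc23)C=C(C)CC1(C)C
F10 | step 7 | (1S,2R)-2-(5,7-dimethoxy-2-oxo-2H-chromen-8-yl)-4,6,6-trimethylcyclohex-3-ene-1-carbonyl chloride | ClC(=O)[C@H]1[C@H](c2c(OC)cc(OC)c3ccc(=O)oc23)C=C(C)CC1(C)C
F11 | step 8 | (1S,2R)-2-(5,7-dimethoxy-2-oxo-2H-chromen-8-yl)-4,6,6-trimethylcyclohex-3-ene-1-carbaldehyde | O=C[C@H]1[C@H](c2c(OC)cc(OC)c3ccc(=O)oc23)C=C(C)CC1(C)C
F12 | step 8 | (5,7-dimethoxy-2-oxo-2H-chromen-8-yl)chromium dichloride | COc1cc(OC)c2ccc(=O)oc2c1[Cr](Cl)Cl
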